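The seven-membered ring is cut at C4–C5 and C8–C8a (azulene numbering). C5–C6(CH3)=C7–C8 is read as isoprene and C4–C3a–C8a as a 2-oxyallyl cation whose carbonyl carbon is the later ring-fusion carbinol C3a. The key step, a (4+3) cycloaddition of isoprene with the 1-methyl-2-oxyallyl cation generated in situ from 3-chlorobutan-2-one, forms both bonds and the whole cyclohept-4-enone in one operation from two achiral liquids. The quaternary C8a is then set by a chiral-imine Michael addition, the cyclopentane by a carbonyl-ene closure onto the ketone, and C5 is oxygenated late and esterified.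

Key step: step 1

Remark: the target is read from its SMILES as the cis-fused (3R,3aS,5R,8aR) isomer, with 3a-OH, 8a-CH3 and the C3 isopropyl on one face and the C5 ester oxygen on the other; locants in the text are azulene locants unless a compound name says otherwise.

Step 1
Reactants: 1 3-chlorobutan-2-one; 2 isoprene (2-methylbuta-1,3-diene)
Product: 4 2,5-dimethylcyclohept-4-en-1-one (racemic), via 1-methyl-2-oxyallyl cation 3 (not isolated)
Conditions: isoprene (excess), Et3N, CF3CH2OH, 0 °C to rt
Reagents that add atoms: none
Why: Triethylamine enolises 1 towards the methyl group and the ionising fluoroalcohol assists loss of chloride, giving the 1-methyl-2-oxyallyl cation 3, which combines with the s-cis conformer of isoprene in a (4+3) cycloaddition. The closest known reaction type is the oxyallyl cation–1,3-diene cycloaddition that turns α-haloketones and isoprene-type dienes into cyclohept-4-enones. The seven-membered ring is closed intermolecularly by two σ-bonds, C2–C3 and C6–C7 of 4, either concerted but asynchronous or stepwise through a zwitterion, and the central diene bond remains as the C4=C5 alkene. The one new stereocenter, C2, forms as a racemate, which is of no consequence because it is planarised and set again in steps 2 and 3. The selectivity needed is regiochemical (5-methyl, not 4-methyl): the first bond should form between C1 of isoprene, its most nucleophilic terminus, and the unsubstituted, less hindered terminus of 3, after which the methyl-bearing enolate carbon closes on C4 of the diene. Excess diene and the weakly nucleophilic medium should disfavour solvent capture and five-membered (3+2) closure.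

Step 2
Reactants: 4 2,5-dimethylcyclohept-4-en-1-one; 5 (R)-1-phenylethylamine
Product: 6 N-[(1R)-1-phenylethyl]imine of 2,5-dimethylcyclohept-4-en-1-one (C2 epimers)
Conditions: 4 Å molecular sieves, toluene, 60 °C
Reagents that add atoms: none
Why: Condensation of ketone and primary amine (imine formation) under dehydrating, acid-free conditions that should leave the ring alkene in place; the C2 epimers equilibrate through the secondary enamine used in step 3, so no stereocenter needs control here.

Step 3
Reactants: 6 N-[(1R)-1-phenylethyl]imine of 2,5-dimethylcyclohept-4-en-1-one; 7 acrolein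
Product: 9 (R)-3-(1,4-dimethyl-7-oxocyclohept-3-en-1-yl)propanal, via Michael adduct imine 8 (not isolated)
Conditions: acrolein, hydroquinone (trace), THF, −20 °C to rt; then 10% aq. AcOH, rt
Reagents that add atoms: water (O)
Why: Aza-ene-type Michael addition of the more substituted secondary enamine tautomer of 6 should occur at the methyl-bearing α-carbon on the face anti to the phenyl group of the auxiliary, which sets the quaternary stereocenter; the (R)-amine is chosen because the (S)-amine gives the opposite spatial arrangement in 2-methylcycloalkanone imines, and mild aqueous acid then hydrolyses 8 to the keto aldehyde.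

Step 4
Reactants: 9 (R)-3-(1,4-dimethyl-7-oxocyclohept-3-en-1-yl)propanal; 10 isopropyltriphenylphosphonium iodide
Product: 12 (R)-2,5-dimethyl-2-(4-methylpent-3-en-1-yl)cyclohept-4-en-1-one, via isopropylidenetriphenylphosphorane 11 (not isolated)
Conditions: n-BuLi, THF, 0 °C; then 9, −78 °C to rt
Reagents that add atoms: none
Why: Wittig olefination with the non-stabilised ylide should be selective for the aldehyde over the hindered α-quaternary ketone at low temperature and installs the trisubstituted alkene needed as ene donor; no stereocenter is formed.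

Step 5
Reactants: 12 (R)-2,5-dimethyl-2-(4-methylpent-3-en-1-yl)cyclohept-4-en-1-one
Product: 13 (3R,3aS,8aR)-6,8a-dimethyl-3-(prop-1-en-2-yl)-2,3,4,5,8,8a-hexahydroazulen-3a(1H)-ol
Conditions: Me2AlCl (2 equiv), CH2Cl2, −78 °C to rt; 1 M HCl work-up
Reagents that add atoms: none
Why: Lewis-acid-promoted intramolecular carbonyl-ene reaction (type 1): the three-atom tether on the α-carbon can reach the activated carbonyl carbon only from its own face, which closes a cis-fused cyclopentanol (3a-OH cis to 8a-CH3), and the concerted transfer of a methyl hydrogen to the carbonyl oxygen needs oxygen and the isopropylidene unit on the same side, which places the C3 isopropenyl cis to 3a-OH.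

Step 6
Reactants: 13 (3R,3aS,8aR)-6,8a-dimethyl-3-(prop-1-en-2-yl)-2,3,4,5,8,8a-hexahydroazulen-3a(1H)-ol
Product: 14 (3R,3aS,8aR)-6,8a-dimethyl-3-(propan-2-yl)-2,3,4,5,8,8a-hexahydroazulen-3a(1H)-ol
Conditions: H2 (1 atm), RhCl(PPh3)3 (cat.), benzene, rt
Reagents that add atoms: none
Why: Homogeneous hydrogenation with RhCl(PPh3)3 should reduce the 1,1-disubstituted isopropenyl alkene much faster than the trisubstituted ring alkene; no stereocenter is touched.

Step 7
Reactants: 14 (3R,3aS,8aR)-6,8a-dimethyl-3-(propan-2-yl)-2,3,4,5,8,8a-hexahydroazulen-3a(1H)-ol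
Product: 15 (3R,3aS,8aR)-6,8a-dimethyl-3-(propan-2-yl)-2,3,4,5,8,8a-hexahydroazulene-3a,5(1H)-diol (C5 epimers)
Conditions: SeO2 (cat.), t-BuOOH, CH2Cl2, rt
Reagents that add atoms: selenium dioxide (O=[Se]=O), reoxidised by tert-butyl hydroperoxide (CC(C)(C)OO)
Why: SeO2 allylic oxidation (ene reaction then [2,3]-sigmatropic shift, Riley oxidation) should functionalise the ring CH2 attached to the methyl-bearing alkene carbon (C5) and keep the alkene in place; the C5 configuration is not controlled here and the epimers, with any enone, are taken on together.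

Step 8
Reactants: 15 (3R,3aS,8aR)-6,8a-dimethyl-3-(propan-2-yl)-2,3,4,5,8,8a-hexahydroazulene-3a,5(1H)-diol (C5 epimers)
Product: 16 (3R,3aS,8aR)-3a-hydroxy-6,8a-dimethyl-3-(propan-2-yl)-1,2,3,3a,4,8a-hexahydroazulen-5(8H)-one
Conditions: Dess–Martin periodinane, NaHCO3, CH2Cl2, 0 °C to rt
Reagents that add atoms: none
Why: Dess–Martin oxidation converts both secondary allylic alcohol epimers into one enone while the tertiary 3a-OH cannot be oxidised; the buffer should prevent retro-aldol opening of the β-hydroxy ketone.

Step 9
Reactants: 16 (3R,3aS,8aR)-3a-hydroxy-6,8a-dimethyl-3-(propan-2-yl)-1,2,3,3a,4,8a-hexahydroazulen-5(8H)-one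
Product: 17 (3R,3aS,5R,8aR)-6,8a-dimethyl-3-(propan-2-yl)-2,3,4,5,8,8a-hexahydroazulene-3a,5(1H)-diol
Conditions: Me4NBH(OAc)3, MeCN/AcOH, −30 °C
Reagents that add atoms: none
Why: Hydroxyl-directed 1,3-anti reduction (Evans–Saksena type): the 3a-hydroxyl displaces an acetate on boron and the resulting alkoxyborohydride delivers hydride to the C5 carbonyl from the face of the 3a-oxygen, so the new C5-OH should be trans to 3a-OH, i.e. (5R).

Step 10
Reactants: 17 (3R,3aS,5R,8aR)-6,8a-dimethyl-3-(propan-2-yl)-2,3,4,5,8,8a-hexahydroazulene-3a,5(1H)-diol; 18 3,4-dimethoxybenzoyl chloride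
Product: 19 (3R,3aS,5R,8aR)-3a-hydroxy-6,8a-dimethyl-3-(propan-2-yl)-1,2,3,3a,4,5,8,8a-octahydroazulen-5-yl 3,4-dimethoxybenzoate (target)
Conditions: pyridine, DMAP (cat.), CH2Cl2, 0 °C to rt
Reagents that add atoms: none
Why: DMAP-catalysed acylation should esterify the secondary allylic C5-OH selectively, because the tertiary ring-fusion 3a-OH is far less reactive; no stereocenter changes.

Compound list
1 | 3-chlorobutan-2-one | CC(=O)C(C)Cl | starting material
2 | isoprene (2-methylbuta-1,3-diene) | C=CC(C)=C | starting material
3 | 1-methyl-2-oxyallyl cation (zwitterion) | C[CH+]C([O-])=C | intermediate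
4 | 2,5-dimethylcyclohept-4-en-1-one (racemic) | CC1CC=C(C)CCC1=O | intermediate
5 | (R)-1-phenylethylamine | C[C@@H](N)c1ccccc1 | starting material
6 | N-[(1R)-1-phenylethyl]imine of 2,5-dimethylcyclohept-4-en-1-one (C2 epimers) | C[C@@H](N=C1CCC(C)=CCC1C)c1ccccc1 | intermediate
7 | acrolein (prop-2-enal) | C=CC=O | starting material
8 | 3-[(1R)-1,4-dimethyl-7-{[(1R)-1-phenylethyl]imino}cyclohept-3-en-1-yl]propanal (Michael adduct imine) | C[C@@H](N=C1CCC(C)=CC[C@@]1(C)CCC=O)c1ccccc1 | intermediate
9 | (R)-3-(1,4-dimethyl-7-oxocyclohept-3-en-1-yl)propanal | O=CCC[C@]1(C)CC=C(C)CCC1=O | intermediate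
10 | isopropyltriphenylphosphonium iodide | CC(C)[P+](c1ccccc1)(c1ccccc1)c1ccccc1.[I-] | starting material
11 | isopropylidenetriphenylphosphorane | CC(C)=P(c1ccccc1)(c1ccccc1)c1ccccc1 | intermediate
12 | (R)-2,5-dimethyl-2-(4-methylpent-3-en-1-yl)cyclohept-4-en-1-one | CC(C)=CCC[C@]1(C)CC=C(C)CCC1=O | intermediate
13 | (3R,3aS,8aR)-6,8a-dimethyl-3-(prop-1-en-2-yl)-2,3,4,5,8,8a-hexahydroazulen-3a(1H)-ol | C1C[C@]2(O)[C@@H](C(C)=C)CC[C@]2(C)CC=C1C | intermediate
14 | (3R,3aS,8aR)-6,8a-dimethyl-3-(propan-2-yl)-2,3,4,5,8,8a-hexahydroazulen-3a(1H)-ol | C1C[C@]2(O)[C@@H](C(C)C)CC[C@]2(C)CC=C1C | intermediate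
15 | (3R,3aS,8aR)-6,8a-dimethyl-3-(propan-2-yl)-2,3,4,5,8,8a-hexahydroazulene-3a,5(1H)-diol, C5 epimers | OC1C[C@]2(O)[C@@H](C(C)C)CC[C@]2(C)CC=C1C | intermediate
16 | (3R,3aS,8aR)-3a-hydroxy-6,8a-dimethyl-3-(propan-2-yl)-1,2,3,3a,4,8a-hexahydroazulen-5(8H)-one | O=C1C[C@]2(O)[C@@H](C(C)C)CC[C@]2(C)CC=C1C | intermediate
17 | (3R,3aS,5R,8aR)-6,8a-dimethyl-3-(propan-2-yl)-2,3,4,5,8,8a-hexahydroazulene-3a,5(1H)-diol | O[C@@H]1C[C@]2(O)[C@@H](C(C)C)CC[C@]2(C)CC=C1C | intermediate
18 | 3,4-dimethoxybenzoyl chloride | COc1ccc(C(=O)Cl)cc1OC | starting material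
19 | (3R,3aS,5R,8aR)-3a-hydroxy-6,8a-dimethyl-3-(propan-2-yl)-1,2,3,3a,4,5,8,8a-octahydroazulen-5-yl 3,4-dimethoxybenzoate | COc1ccc(C(=O)O[C@@H]2C[C@]3(O)[C@@H](C(C)C)CC[C@]3(C)CC=C2C)cc1OC | target

Total step count: 10. Longest linear sequence: 10 steps (1 and 2 to 19).

Steps most likely to fail

Step 1. The open-chain diene may react sluggishly, so that solvent capture of the oxyallyl cation or five-membered closure competes, and the regiochemical preference between the two oxyallyl termini may be low, giving the 4-methyl isomer alongside 4. The fallback sets out from 1 and comes back at 4 by ring-closing metathesis instead of cycloaddition. Radical allylation of 1 with allyltributylstannane (AIBN, benzene, 80 °C) should give 3-methylhex-5-en-2-one F1. Kinetic deprotonation at the methyl group (LDA, THF, −78 °C) and alkylation with 3-bromo-2-methylprop-1-ene should give 4,8-dimethylnona-1,8-dien-5-one F2. The second-generation Grubbs catalyst (CH2Cl2, 40 °C) should then close the trisubstituted ring alkene and deliver 4 as one regioisomer.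

Step 3. Acrolein may polymerise, or its aldehyde may condense with the imine nitrogen of the adduct (aza-annulation), and facial discrimination may be incomplete. If the enantiomeric purity is short of complete, crystallisation of diol 17 or of the ester 19 is foreseen. The fallback sets out from 6 and comes back at 9 by using an ester acceptor and adjusting the oxidation level afterwards. Michael addition of 6 to methyl acrylate (THF, rt) should give methyl 3-[(1R)-1,4-dimethyl-7-{[(1R)-1-phenylethyl]imino}cyclohept-3-en-1-yl]propanoate F3, hydrolysed with aqueous acetic acid to methyl 3-[(1R)-1,4-dimethyl-7-oxocyclohept-3-en-1-yl]propanoate F4. LiAlH4 (Et2O, 0 °C) should reduce both carbonyl groups to (2R)-2-(3-hydroxypropyl)-2,5-dimethylcyclohept-4-en-1-ol F5, and Swern oxidation of both hydroxyls returns keto aldehyde 9.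

Step 5. The unactivated, α-quaternary ketone is a weak enophile, and a stepwise zwitterionic Prins pathway may lead to chloride capture, proton loss to other alkenes, or the trans arrangement of 3a-OH and the C3 substituent. The fallback sets out from 9 and comes back at 13 by replacing the ene donor with an allylsilane nucleophile. Ethyltriphenylphosphonium bromide and n-BuLi give ethylidenetriphenylphosphorane F6, which is alkylated with (iodomethyl)trimethylsilane to triphenyl[1-(trimethylsilyl)propan-2-yl]phosphonium iodide F7 and deprotonated to triphenyl[1-(trimethylsilyl)propan-2-ylidene]phosphorane F8. Wittig reaction of F8 with the aldehyde of 9 should give (R)-2,5-dimethyl-2-[4-methyl-5-(trimethylsilyl)pent-3-en-1-yl]cyclohept-4-en-1-one F9. Intramolecular Hosomi–Sakurai allylation of the ketone (TiCl4, CH2Cl2, −78 °C) should then form the C3–C3a bond with loss of silicon and give 13; if this Lewis-acid mode does not give the cis isomer, fluoride-triggered closure is the alternative.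

Further compounds
F1 | step 1 | 3-methylhex-5-en-2-one | CC(=O)C(C)CC=C
F2 | step 1 | 4,8-dimethylnona-1,8-dien-5-one | C=CCC(C)C(=O)CCC(C)=C
F3 | step 3 | methyl 3-[(1R)-1,4-dimethyl-7-{[(1R)-1-phenylethyl]imino}cyclohept-3-en-1-yl]propanoate | COC(=O)CC[C@]1(C)CC=C(C)CCC1=N[C@H](C)c1ccccc1
F4 | step 3 | methyl 3-[(1R)-1,4-dimethyl-7-oxocyclohept-3-en-1-yl]propanoate | COC(=O)CC[C@]1(C)CC=C(C)CCC1=O
F5 | step 3 | (2R)-2-(3-hydroxypropyl)-2,5-dimethylcyclohept-4-en-1-ol (carbinol epimers) | OCCC[C@]1(C)CC=C(C)CCC1O
F6 | step 5 | ethylidenetriphenylphosphorane | CC=P(c1ccccc1)(c1ccccc1)c1ccccc1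
F7 | step 5 | triphenyl[1-(trimethylsilyl)propan-2-yl]phosphonium iodide | C[Si](C)(C)CC(C)[P+](c1ccccc1)(c1ccccc1)c1ccccc1.[I-]
F8 | step 5 | triphenyl[1-(trimethylsilyl)propan-2-ylidene]phosphorane | C[Si](C)(C)CC(C)=P(c1ccccc1)(c1ccccc1)c1ccccc1
F9 | step 5 | (R)-2,5-dimethyl-2-[4-methyl-5-(trimethylsilyl)pent-3-en-1-yl]cyclohept-4-en-1-one | C[Si](C)(C)CC(C)=CCC[C@]1(C)CC=C(C)CCC1=O
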